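**Retrosynthetic overview**

- Target 16 comes from diaryl ketone 15 by C=O to CH2 reduction. 15 comes from 14 by one BCl3 operation that cleaves the methyl ether ortho to the carbonyl (chelation) and both benzyl ethers.
- 14 is assembled in one pot by a three-component aryne coupling. 3,5-Dimethoxybenzyne (from 3) takes up phenethyl Grignard 7, which forms the bond from ring A C-1 to the CH2 of the ethylene bridge. The aryl–Mg left at C-2 is then acylated with Weinreb amide 10.
- Enabling feature: in ring A (the central benzene; C-1 carries CH2CH2Ar, C-2 the 4-hydroxybenzyl group, C-3 OH, C-5 OMe), C-1 is meta to both oxygens, while C-2 is ortho to O-3 and para to O-5. C-1/C-2 therefore map onto the triple bond of a 3,5-dialkoxybenzyne, whose 3-alkoxy group steers a carbon nucleophile to C-1 and leaves the metal on C-2.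
- 3 comes from 3,5-dimethoxyphenol (ortho-iodination, triflation), 7 from 3-(2-hydroxyethyl)phenol and 10 from 4-(benzyloxy)benzoic acid.
- No ring is constructed: all three benzene rings are purchased arenes.

Key step: step 7

Remark: the target has no stereocentre, so no stereocontrol is needed; 1, 4 and 8 are taken as commercial.

**Route**

Step 1
Reactants: 1 3,5-dimethoxyphenol
Product: 2 2-iodo-3,5-dimethoxyphenol
Conditions: NIS (1.0 equiv), CH2Cl2, 0 °C, dark
Reagents that add atoms: N-iodosuccinimide, O=C1CCC(=O)N1I
Why: Electrophilic aromatic iodination; in a non-polar solvent the phenolic OH should direct iodine to its ortho position (also para to one OMe) rather than to the site between the two methoxy groups, and any 4-iodo isomer would be removed by chromatography.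

Step 2
Reactants: 2 2-iodo-3,5-dimethoxyphenol
Product: 3 2-iodo-3,5-dimethoxyphenyl trifluoromethanesulfonate
Conditions: Tf2O, pyridine, CH2Cl2, 0 °C
Reagents that add atoms: trifluoromethanesulfonic anhydride, O=S(=O)(OS(=O)(=O)C(F)(F)F)C(F)(F)F
Why: Routine O-sulfonylation of a phenol, which turns the oxygen next to iodine into the leaving group needed for low-temperature aryne generation.

Step 3
Reactants: 4 3-(2-hydroxyethyl)phenol
Product: 5 2-[3-(benzyloxy)phenyl]ethanol
Conditions: BnBr, K2CO3, acetone, reflux
Reagents that add atoms: benzyl bromide, BrCc1ccccc1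
Why: Williamson ether synthesis; K2CO3 deprotonates only the phenol, so the primary alcohol should stay free.

Step 4
Reactants: 5 2-[3-(benzyloxy)phenyl]ethanol
Product: 6 1-(benzyloxy)-3-(2-bromoethyl)benzene
Conditions: CBr4, PPh3, CH2Cl2, 0 °C to rt
Reagents that add atoms: carbon tetrabromide, BrC(Br)(Br)Br
Why: Appel reaction; bromide displaces the alkoxyphosphonium group at a primary carbon under neutral conditions that leave the benzyl ether intact.

Step 5
Reactants: 6 1-(benzyloxy)-3-(2-bromoethyl)benzene
Product: 7 {2-[3-(benzyloxy)phenyl]ethyl}magnesium bromide (titrated THF solution, used directly)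
Conditions: Mg turnings (1,2-dibromoethane activation), THF, rt to 40 °C, slow addition
Reagents that add atoms: magnesium, [Mg]
Why: Grignard formation by insertion of magnesium into the primary C–Br bond; slow addition limits Wurtz coupling and the aryl benzyl ether is inert.

Step 6
Reactants: 8 4-(benzyloxy)benzoic acid
Product: 10 4-(benzyloxy)-N-methoxy-N-methylbenzamide, via acyl imidazolide 9 (not isolated)
Conditions: CDI, CH2Cl2, rt; then MeNH(OMe)·HCl, rt
Reagents that add atoms: N,O-dimethylhydroxylamine hydrochloride, CNOC.Cl
Why: Standard Weinreb amide synthesis by acyl substitution on a CDI-derived acyl imidazolide.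

Step 7
Reactants: 3 2-iodo-3,5-dimethoxyphenyl trifluoromethanesulfonate; 7 {2-[3-(benzyloxy)phenyl]ethyl}magnesium bromide; 10 4-(benzyloxy)-N-methoxy-N-methylbenzamide
Product: 14 [4-(benzyloxy)phenyl](2-{2-[3-(benzyloxy)phenyl]ethyl}-4,6-dimethoxyphenyl)methanone, via magnesiated aryl triflate 11 (not isolated), via dimethoxybenzyne 12 (not isolated), via arylmagnesium adduct 13 (not isolated)
Conditions: 3 added slowly to 7 (2.4 equiv), THF, −78 °C to 0 °C; then 10 (1.6 equiv), 0 °C to rt; aq NH4Cl
Reagents that add atoms: none
Why: One equivalent of 7 should undergo iodine–magnesium exchange with 3 to give 11, which loses magnesium bromide triflate to give aryne 12; a second equivalent of 7 then adds its CH2 carbon to the aryne carbon that carried the triflate (meta to both OMe groups), leaving the magnesium in 13 on the neighbouring carbon next to OMe. Acylation of 13 by Weinreb amide 10 proceeds through a chelated tetrahedral intermediate that collapses to ketone 14 only on work-up, so over-addition is excluded. The closest known reaction type is the carbomagnesiation of arynes generated from 2-iodoaryl sulfonates by halogen–magnesium exchange, followed by electrophilic trapping of the new arylmagnesium (three-component aryne coupling). No ring is closed and no stereocentre is formed. The step needs regioselective addition to the unsymmetrical triple bond, and this is secured by the methoxy group adjacent to it: aryne distortion, inductive stabilisation and Mg–O coordination all favour attack at the distal carbon, and the second methoxy group is meta to that carbon. Keeping 7 in excess during slow addition of 3 should suppress addition of 13 to a second aryne.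

Step 8
Reactants: 14 [4-(benzyloxy)phenyl](2-{2-[3-(benzyloxy)phenyl]ethyl}-4,6-dimethoxyphenyl)methanone
Product: 15 (4-hydroxyphenyl){2-hydroxy-6-[2-(3-hydroxyphenyl)ethyl]-4-methoxyphenyl}methanone
Conditions: BCl3 (6 equiv), pentamethylbenzene (6 equiv), CH2Cl2, −78 °C to 0 °C; MeOH, then H2O
Reagents that add atoms: none
Why: Lewis-acid ether cleavage; boron bound to the ketone oxygen chelates the ortho methoxy oxygen and cleaves only that methyl ether, and both aryl benzyl ethers are cleaved with pentamethylbenzene trapping the benzyl cations, while the unchelated methoxy group para to the carbonyl should survive at or below 0 °C.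

Step 9
Reactants: 15 (4-hydroxyphenyl){2-hydroxy-6-[2-(3-hydroxyphenyl)ethyl]-4-methoxyphenyl}methanone
Product: 16 2-[(4-hydroxyphenyl)methyl]-3-[2-(3-hydroxyphenyl)ethyl]-5-methoxyphenol (IN1159)
Conditions: Et3SiH (5 equiv), TFA/CH2Cl2, 0 °C to 40 °C
Reagents that add atoms: none
Why: Ionic hydrogenation of an electron-rich diaryl ketone; protonation, hydride transfer, ionisation of the benzhydrol to a cation stabilised by the ortho-hydroxy/para-methoxy ring and the para-hydroxyphenyl ring, and a second hydride transfer should give the diarylmethane, with phenols and the bibenzyl chain inert.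

**Compound list**

1 | 3,5-dimethoxyphenol | COc1cc(O)cc(OC)c1 | starting material
2 | 2-iodo-3,5-dimethoxyphenol | COc1cc(O)c(I)c(OC)c1 | intermediate
3 | 2-iodo-3,5-dimethoxyphenyl trifluoromethanesulfonate | COc1cc(OS(=O)(=O)C(F)(F)F)c(I)c(OC)c1 | intermediate
4 | 3-(2-hydroxyethyl)phenol | OCCc1cccc(O)c1 | starting material
5 | 2-[3-(benzyloxy)phenyl]ethanol | OCCc1cccc(OCc2ccccc2)c1 | intermediate
6 | 1-(benzyloxy)-3-(2-bromoethyl)benzene | BrCCc1cccc(OCc2ccccc2)c1 | intermediate
7 | {2-[3-(benzyloxy)phenyl]ethyl}magnesium bromide | Br[Mg]CCc1cccc(OCc2ccccc2)c1 | intermediate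
8 | 4-(benzyloxy)benzoic acid | OC(=O)c1ccc(OCc2ccccc2)cc1 | starting material
9 | [4-(benzyloxy)phenyl](1H-imidazol-1-yl)methanone | O=C(c1ccc(OCc2ccccc2)cc1)n1ccnc1 | intermediate
10 | 4-(benzyloxy)-N-methoxy-N-methylbenzamide | CON(C)C(=O)c1ccc(OCc2ccccc2)cc1 | intermediate
11 | (2,4-dimethoxy-6-{[(trifluoromethyl)sulfonyl]oxy}phenyl)magnesium bromide | COc1cc(OS(=O)(=O)C(F)(F)F)c([Mg]Br)c(OC)c1 | intermediate
12 | 3,5-dimethoxybenzyne (1,2-didehydro-3,5-dimethoxybenzene) | COC1=CC(OC)=CC#C1 | intermediate
13 | (2-{2-[3-(benzyloxy)phenyl]ethyl}-4,6-dimethoxyphenyl)magnesium bromide | COc1cc(OC)c([Mg]Br)c(CCc2cccc(OCc3ccccc3)c2)c1 | intermediate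
14 | [4-(benzyloxy)phenyl](2-{2-[3-(benzyloxy)phenyl]ethyl}-4,6-dimethoxyphenyl)methanone | COc1cc(OC)c(C(=O)c2ccc(OCc3ccccc3)cc2)c(CCc2cccc(OCc3ccccc3)c2)c1 | intermediate
15 | (4-hydroxyphenyl){2-hydroxy-6-[2-(3-hydroxyphenyl)ethyl]-4-methoxyphenyl}methanone | COc1cc(O)c(C(=O)c2ccc(O)cc2)c(CCc2cccc(O)c2)c1 | intermediate
16 | 2-[(4-hydroxyphenyl)methyl]-3-[2-(3-hydroxyphenyl)ethyl]-5-methoxyphenol (IN1159) | COc1cc(O)c(Cc2ccc(O)cc2)c(CCc2cccc(O)c2)c1 | target

**Totals**

Total step count: 9. Longest linear sequence: 6 steps (steps 3, 4, 5, 7, 8, 9).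

**Steps most likely to fail, with fallbacks**

Step 7. Several processes could erode the coupling: anionic thia-Fries migration or protonation of the magnesiated triflate instead of elimination; hydride transfer from the β-CH2 of the Grignard reagent to the aryne; addition of the new arylmagnesium to a second aryne; and slow acylation of the doubly ortho-substituted arylmagnesium. The fallback builds the same two bonds stepwise by known chemistry, setting out from 1 and 7 and returning at 14. Compound 1 would be triflated (Tf2O, pyridine) to 3,5-dimethoxyphenyl trifluoromethanesulfonate F1. Kumada–Corriu coupling of F1 with 7 (PdCl2(dppf), THF, reflux) should give 1-{2-[3-(benzyloxy)phenyl]ethyl}-3,5-dimethoxybenzene F2. Bromination with NBS in MeCN at 0 °C is expected at the ring position between the alkyl chain and a methoxy group (para to the other methoxy group), giving 2-bromo-1-{2-[3-(benzyloxy)phenyl]ethyl}-3,5-dimethoxybenzene F3. Bromine–lithium exchange (n-BuLi, THF, −78 °C) would give (2-{2-[3-(benzyloxy)phenyl]ethyl}-4,6-dimethoxyphenyl)lithium F4, which is acylated with 10 to give 14.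

Step 1. Competing iodination at the position para to the hydroxyl group (between the two methoxy groups) and over-iodination could lower the supply of 2. The fallback fixes the regiochemistry by directed ortho-metalation, setting out from 1 and returning at 2. Compound 1 would be carbamoylated (ClCONEt2, K2CO3, MeCN, reflux) to 3,5-dimethoxyphenyl N,N-diethylcarbamate F5. Lithiation with s-BuLi/TMEDA in THF at −78 °C should occur between the carbamate and a methoxy group to give [2-(diethylcarbamoyloxy)-4,6-dimethoxyphenyl]lithium F6, which is quenched with I2 at −78 °C (before any anionic Fries shift) to give 2-iodo-3,5-dimethoxyphenyl N,N-diethylcarbamate F7. Hydrolysis (NaOH, EtOH/H2O, reflux) would give 2.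

Step 8. Loss of discrimination between the two methyl ethers on warming, or Friedel–Crafts benzylation of the electron-rich rings if cation trapping is inefficient, could spoil the global deprotection. The fallback separates the two tasks, setting out from 14 and returning at 16, bypassing 15 and step 9. Chelation-selective demethylation with MgI2 etherate (toluene/Et2O, 80 °C; dilute HCl work-up) should leave the benzyl ethers and give [4-(benzyloxy)phenyl](2-{2-[3-(benzyloxy)phenyl]ethyl}-6-hydroxy-4-methoxyphenyl)methanone F8. Hydrogenation of F8 (H2, Pd/C, EtOAc/AcOH) should remove both benzyl groups and reduce the diaryl ketone through the benzhydrol to the methylene group, giving 16 directly.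

**Further compounds**

F1 | step 7 | 3,5-dimethoxyphenyl trifluoromethanesulfonate | COc1cc(OC)cc(OS(=O)(=O)C(F)(F)F)c1
F2 | step 7 | 1-{2-[3-(benzyloxy)phenyl]ethyl}-3,5-dimethoxybenzene | COc1cc(OC)cc(CCc2cccc(OCc3ccccc3)c2)c1
F3 | step 7 | 2-bromo-1-{2-[3-(benzyloxy)phenyl]ethyl}-3,5-dimethoxybenzene | COc1cc(OC)c(Br)c(CCc2cccc(OCc3ccccc3)c2)c1
F4 | step 7 | (2-{2-[3-(benzyloxy)phenyl]ethyl}-4,6-dimethoxyphenyl)lithium | [Li]c1c(OC)cc(OC)cc1CCc1cccc(OCc2ccccc2)c1
F5 | step 1 | 3,5-dimethoxyphenyl N,N-diethylcarbamate | CCN(CC)C(=O)Oc1cc(OC)cc(OC)c1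
F6 | step 1 | [2-(diethylcarbamoyloxy)-4,6-dimethoxyphenyl]lithium | CCN(CC)C(=O)Oc1cc(OC)cc(OC)c1[Li]
F7 | step 1 | 2-iodo-3,5-dimethoxyphenyl N,N-diethylcarbamate | CCN(CC)C(=O)Oc1cc(OC)cc(OC)c1I
F8 | step 8 | [4-(benzyloxy)phenyl](2-{2-[3-(benzyloxy)phenyl]ethyl}-6-hydroxy-4-methoxyphenyl)methanone | COc1cc(O)c(C(=O)c2ccc(OCc3ccccc3)cc2)c(CCc2cccc(OCc3ccccc3)c2)c1
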